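**Retrosynthetic overview**
- The C8 ester is made last from the 8-hydroxy lactone and a chlorohydrin acid obtained from (E)-2-methylbut-2-en-1-ol (Sharpless epoxidation, oxidation, HCl opening).
- The ten-membered carbocycle (C6–C7 bond) and the γ-lactone (O6–C12) are closed together by a CrCl2 allylation–lactonisation of an acyclic epoxy aldehyde carrying an allylic bromide.
- C7 is a one-carbon linchpin placed between two aldehyde carbons: a 3-bromo-2-(bromomethyl)acrylate first adds to the C8 aldehyde (acyclic Felkin control), and its second C–Br bond is kept for the ring closure onto C6.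
- The C8 aldehyde / C9 acetate comes from a Nozaki–Hiyama–Kishi coupling of a (Z)-2-iodoenoate with (R)-glyceraldehyde acetonide, then glycol cleavage; C1–C6 come from geraniol.
- Ring order: epoxide first (Sharpless epoxidation on the open chain), then the ten-membered ring and the lactone in one operation.

Assumption: locants C1–C15 in the text follow germacrane numbering of the target (epoxide C4–C5, lactone oxygen on C6, acyloxy groups on C8 and C9, C14 = ester carbon on C10, C11–C13 = acrylate unit).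

**Route**

Step 1
Reactants: 1 geraniol
Product: 2 triethyl{[(2E)-3,7-dimethylocta-2,6-dien-1-yl]oxy}silane
Conditions: TESCl, imidazole, CH2Cl2, 0 °C
Reagents that add atoms: triethylsilyl chloride, CC[Si](Cl)(CC)CC
Why: Standard silyl ether protection of the primary allylic alcohol, the TES group being chosen because the acid of step 6 removes it without a separate step.

Step 2
Reactants: 2 triethyl{[(2E)-3,7-dimethylocta-2,6-dien-1-yl]oxy}silane
Product: 4 (4E)-4-methyl-6-[(triethylsilyl)oxy]hex-4-enal, via ozonide 3 (not isolated)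
Conditions: O3 (1 equiv), CH2Cl2, pyridine (cat.), −78 °C (Sudan Red 7B end-point); then PPh3, −78 °C to rt
Reagents that add atoms: ozone, [O-][O+]=O
Why: Ozonolysis with reductive work-up cleaves the more electron-rich terminal double bond, the other one being deactivated by the allylic silyloxy group.

Step 3
Reactants: 4 (4E)-4-methyl-6-[(triethylsilyl)oxy]hex-4-enal; 5 methyl (triphenylphosphoranylidene)acetate
Product: 7 methyl (2Z,6E)-2-iodo-6-methyl-8-[(triethylsilyl)oxy]octa-2,6-dienoate, via iodo ylide 6 (not isolated)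
Conditions: 5, NIS, CH2Cl2, −20 °C; then 4, −20 °C to rt
Reagents that add atoms: N-iodosuccinimide, O=C1CCC(=O)N1I
Why: Wittig olefination with the iodinated stabilised ylide (iodo-Wittig reaction) puts the ester trans to the chain, which is the (Z)-2-iodoenoate.

Step 4
Reactants: 7 methyl (2Z,6E)-2-iodo-6-methyl-8-[(triethylsilyl)oxy]octa-2,6-dienoate; 8 (4R)-2,2-dimethyl-1,3-dioxolane-4-carbaldehyde
Product: 9 methyl (2E,6E)-2-[(S)-[(4R)-2,2-dimethyl-1,3-dioxolan-4-yl](hydroxy)methyl]-6-methyl-8-[(triethylsilyl)oxy]octa-2,6-dienoate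
Conditions: CrCl2 (4 equiv), NiCl2 (2 mol%), DMF, rt
Reagents that add atoms: none
Why: Nozaki–Hiyama–Kishi alkenylation in which the alkenylchromium formed with retention adds to the α-alkoxy aldehyde under Felkin–Anh control (C–O bond anti to the nucleophile) to give the 9S, 8,9-anti alcohol, the C1=C10 geometry being also the thermodynamic one.

Step 5
Reactants: 9 methyl (2E,6E)-2-[(S)-[(4R)-2,2-dimethyl-1,3-dioxolan-4-yl](hydroxy)methyl]-6-methyl-8-[(triethylsilyl)oxy]octa-2,6-dienoate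
Product: 10 methyl (2E,6E)-2-[(S)-(acetyloxy)[(4R)-2,2-dimethyl-1,3-dioxolan-4-yl]methyl]-6-methyl-8-[(triethylsilyl)oxy]octa-2,6-dienoate
Conditions: Ac2O, pyridine, DMAP (cat.), CH2Cl2, 0 °C
Reagents that add atoms: acetic anhydride, CC(=O)OC(C)=O
Why: DMAP-catalysed acetylation installs the C9 acetate of the target and protects this oxygen from the glycol cleavage that follows.

Step 6
Reactants: 10 methyl (2E,6E)-2-[(S)-(acetyloxy)[(4R)-2,2-dimethyl-1,3-dioxolan-4-yl]methyl]-6-methyl-8-[(triethylsilyl)oxy]octa-2,6-dienoate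
Product: 12 methyl (2E,6E)-2-[(1S)-1-(acetyloxy)-2-oxoethyl]-8-hydroxy-6-methylocta-2,6-dienoate, via triol 11 (not isolated)
Conditions: H5IO6 (2.5 equiv), THF/H2O (4:1), 0 °C to rt
Reagents that add atoms: none
Why: Periodic acid hydrolyses the terminal acetonide and the TES ether and cleaves the freed 1,2-diol in the same pot (glycol cleavage), so the spent glyceraldehyde stereocentre becomes the C8 aldehyde while C9 is untouched.

Step 7
Reactants: 13 methyl 2-(bromomethyl)prop-2-enoate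
Product: 15 methyl (2Z)-3-bromo-2-(bromomethyl)prop-2-enoate, via tribromide 14 (not isolated)
Conditions: Br2, CH2Cl2, 0 °C; then i-Pr2NEt, 0 °C to rt
Reagents that add atoms: bromine, BrBr
Why: Bromine addition to the acrylate followed by base-induced dehydrobromination of the activated α-bromo ester gives the linchpin, whose double-bond geometry is irrelevant because it is used as an allylmetal.

Step 8
Reactants: 12 methyl (2E,6E)-2-[(1S)-1-(acetyloxy)-2-oxoethyl]-8-hydroxy-6-methylocta-2,6-dienoate; 15 methyl (2Z)-3-bromo-2-(bromomethyl)prop-2-enoate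
Product: 16 methyl (2E,6E)-2-[(1S,2S)-1-(acetyloxy)-3-bromo-2-hydroxy-4-(methoxycarbonyl)pent-4-en-1-yl]-8-hydroxy-6-methylocta-2,6-dienoate (both C7 epimers)
Conditions: In powder (1.2 equiv), 15 (1.5 equiv), THF/H2O (3:1), rt
Reagents that add atoms: none
Why: Proposed new method: indium inserts only into the allylic C–Br bond of 15 and the 3-bromo-2-(methoxycarbonyl)allylindium adds through its bromine-bearing γ-carbon to the aldehyde in a cyclic SE2' transition state, with Felkin–Anh control by the α-acetoxy centre giving the 8,9-anti alcohol (8R in target terms) while C7 stays an irrelevant epimer mixture; the closest known reaction types are the indium Barbier reaction of 2-(bromomethyl)acrylates and the indium γ-bromoallylation of aldehydes with 1,3-dibromopropene.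

Step 9
Reactants: 16 methyl (2E,6E)-2-[(1S,2S)-1-(acetyloxy)-3-bromo-2-hydroxy-4-(methoxycarbonyl)pent-4-en-1-yl]-8-hydroxy-6-methylocta-2,6-dienoate
Product: 17 methyl (2E)-2-[(1S,2S)-1-(acetyloxy)-3-bromo-2-hydroxy-4-(methoxycarbonyl)pent-4-en-1-yl]-5-[(2R,3R)-3-(hydroxymethyl)-2-methyloxiran-2-yl]pent-2-enoate
Conditions: Ti(OiPr)4 (20 mol%), D-(−)-diethyl tartrate (24 mol%), t-BuOOH, 4 Å MS, CH2Cl2, −20 °C
Reagents that add atoms: tert-butyl hydroperoxide, CC(C)(C)OO
Why: Sharpless asymmetric epoxidation of the primary allylic alcohol with the D-(−)-tartrate catalyst sets C4 and C5 (both R) by reagent control as for geraniol, the electron-poor double bonds being inert.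

Step 10
Reactants: 17 methyl (2E)-2-[(1S,2S)-1-(acetyloxy)-3-bromo-2-hydroxy-4-(methoxycarbonyl)pent-4-en-1-yl]-5-[(2R,3R)-3-(hydroxymethyl)-2-methyloxiran-2-yl]pent-2-enoate
Product: 18 methyl (2E)-2-[(1S,2S)-1-(acetyloxy)-3-bromo-2-hydroxy-4-(methoxycarbonyl)pent-4-en-1-yl]-5-[(2R,3S)-3-formyl-2-methyloxiran-2-yl]pent-2-enoate
Conditions: TEMPO (10 mol%), PhI(OAc)2, CH2Cl2, rt
Reagents that add atoms: none
Why: The oxoammonium (TEMPO) oxidation takes the primary alcohol to the aldehyde selectively over the hindered secondary C8 hydroxyl and does not epimerise the epoxy aldehyde.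

Step 11
Reactants: 18 methyl (2E)-2-[(1S,2S)-1-(acetyloxy)-3-bromo-2-hydroxy-4-(methoxycarbonyl)pent-4-en-1-yl]-5-[(2R,3S)-3-formyl-2-methyloxiran-2-yl]pent-2-enoate
Product: 20 methyl (1(10)E,4R,5R,6S,7R,8R,9S)-9-acetoxy-4,5-epoxy-8-hydroxygermacra-1(10),11(13)-dien-12,6-olid-14-oate, via seco hydroxy ester 19 (not isolated)
Conditions: CrCl2 (6 equiv), DMF/THF (1:1), 0.002 M, slow addition, rt; aq. NH4Cl
Reagents that add atoms: none
Why: Intramolecular chromium-mediated Barbier allylation (Nozaki–Hiyama type) in which the 2-(methoxycarbonyl)allylchromium adds through C7 to the epoxy aldehyde and the chromium alkoxide on O6 then lactonises onto the ester, so the carbocycle and the lactone form in one operation; C6 (S) and C7 (R) are expected from the ten-membered transition state that leads to the trans-fused lactone, as in related closures of (Z)-configured epoxy aldehydes, while the neutral C8 hydroxyl is a poor leaving group and a poorer acyl acceptor than the alkoxide.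

Step 12
Reactants: 21 (2E)-2-methylbut-2-en-1-ol
Product: 22 [(2R,3R)-2,3-dimethyloxiran-2-yl]methanol
Conditions: Ti(OiPr)4 (10 mol%), D-(−)-diethyl tartrate (12 mol%), t-BuOOH, 4 Å MS, CH2Cl2, −20 °C
Reagents that add atoms: tert-butyl hydroperoxide, CC(C)(C)OO
Why: Sharpless asymmetric epoxidation of the (E)-allylic alcohol gives the (2R,3R)-epoxy alcohol by reagent control.

Step 13
Reactants: 22 [(2R,3R)-2,3-dimethyloxiran-2-yl]methanol
Product: 23 (2S,3R)-2,3-dimethyloxirane-2-carboxylic acid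
Conditions: TEMPO (cat.), PhI(OAc)2 (2.2 equiv), MeCN/H2O (1:1), rt
Reagents that add atoms: water, O
Why: TEMPO oxidation in aqueous medium takes the primary alcohol through the aldehyde hydrate to the acid without touching the two epoxide stereocentres.

Step 14
Reactants: 23 (2S,3R)-2,3-dimethyloxirane-2-carboxylic acid
Product: 24 (2R,3S)-3-chloro-2-hydroxy-2-methylbutanoic acid
Conditions: HCl (4 M in 1,4-dioxane), 0 °C to rt
Reagents that add atoms: hydrogen chloride, Cl
Why: Acid-mediated epoxide opening in which chloride attacks the β-carbon C3 in SN2 fashion with inversion, attack at the quaternary carboxyl-bearing C2 being disfavoured sterically and electronically.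

Step 15
Reactants: 20 methyl (1(10)E,4R,5R,6S,7R,8R,9S)-9-acetoxy-4,5-epoxy-8-hydroxygermacra-1(10),11(13)-dien-12,6-olid-14-oate; 24 (2R,3S)-3-chloro-2-hydroxy-2-methylbutanoic acid
Product: 26 methyl (1(10)E,4R,5R,6S,7R,8R,9S)-9-acetoxy-8-{[(2R,3S)-3-chloro-2-hydroxy-2-methylbutanoyl]oxy}-4,5-epoxygermacra-1(10),11(13)-dien-12,6-olid-14-oate, via mixed anhydride 25 (not isolated)
Conditions: 24, 2,4,6-Cl3C6H2COCl, Et3N, THF, rt; then 20, DMAP, toluene, rt
Reagents that add atoms: none
Why: Yamaguchi esterification in which the C8 hydroxyl attacks the aliphatic carbonyl of the mixed anhydride under DMAP catalysis, the tertiary hydroxyl of the acid being too hindered to compete and no stereocentre being touched.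

**Compound list**

1 | geraniol, (2E)-3,7-dimethylocta-2,6-dien-1-ol | CC(C)=CCC/C(C)=C/CO | starting material
2 | triethyl{[(2E)-3,7-dimethylocta-2,6-dien-1-yl]oxy}silane | CC(C)=CCC/C(C)=C/CO[Si](CC)(CC)CC | intermediate
3 | 3,3-dimethyl-5-{(3E)-3-methyl-5-[(triethylsilyl)oxy]pent-3-en-1-yl}-1,2,4-trioxolane | CC1(C)OOC(CC/C(C)=C/CO[Si](CC)(CC)CC)O1 | intermediate
4 | (4E)-4-methyl-6-[(triethylsilyl)oxy]hex-4-enal | O=CCC/C(C)=C/CO[Si](CC)(CC)CC | intermediate
5 | methyl (triphenylphosphoranylidene)acetate | COC(=O)C=P(c1ccccc1)(c1ccccc1)c1ccccc1 | starting material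
6 | methyl iodo(triphenylphosphoranylidene)acetate | COC(=O)C(I)=P(c1ccccc1)(c1ccccc1)c1ccccc1 | intermediate
7 | methyl (2Z,6E)-2-iodo-6-methyl-8-[(triethylsilyl)oxy]octa-2,6-dienoate | COC(=O)/C(I)=C/CC/C(C)=C/CO[Si](CC)(CC)CC | intermediate
8 | (4R)-2,2-dimethyl-1,3-dioxolane-4-carbaldehyde, (R)-glyceraldehyde acetonide | O=C[C@H]1COC(C)(C)O1 | starting material
9 | methyl (2E,6E)-2-[(S)-[(4R)-2,2-dimethyl-1,3-dioxolan-4-yl](hydroxy)methyl]-6-methyl-8-[(triethylsilyl)oxy]octa-2,6-dienoate | CC1(C)OC[C@@H](O1)[C@@H](O)/C(C(=O)OC)=C\CC/C(C)=C/CO[Si](CC)(CC)CC | intermediate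
10 | methyl (2E,6E)-2-[(S)-(acetyloxy)[(4R)-2,2-dimethyl-1,3-dioxolan-4-yl]methyl]-6-methyl-8-[(triethylsilyl)oxy]octa-2,6-dienoate | CC1(C)OC[C@@H](O1)[C@@H](OC(C)=O)/C(C(=O)OC)=C\CC/C(C)=C/CO[Si](CC)(CC)CC | intermediate
11 | methyl (2E,6E)-2-[(1S,2R)-1-(acetyloxy)-2,3-dihydroxypropyl]-8-hydroxy-6-methylocta-2,6-dienoate | OC[C@@H](O)[C@@H](OC(C)=O)/C(C(=O)OC)=C\CC/C(C)=C/CO | intermediate
12 | methyl (2E,6E)-2-[(1S)-1-(acetyloxy)-2-oxoethyl]-8-hydroxy-6-methylocta-2,6-dienoate | O=C[C@@H](OC(C)=O)/C(C(=O)OC)=C\CC/C(C)=C/CO | intermediate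
13 | methyl 2-(bromomethyl)prop-2-enoate | COC(=O)C(=C)CBr | starting material
14 | methyl 2,3-dibromo-2-(bromomethyl)propanoate | COC(=O)C(Br)(CBr)CBr | intermediate
15 | methyl (2Z)-3-bromo-2-(bromomethyl)prop-2-enoate | COC(=O)/C(CBr)=C/Br | intermediate
16 | methyl (2E,6E)-2-[(1S,2S)-1-(acetyloxy)-3-bromo-2-hydroxy-4-(methoxycarbonyl)pent-4-en-1-yl]-8-hydroxy-6-methylocta-2,6-dienoate (both C7 epimers) | COC(=O)C(=C)C(Br)[C@@H](O)[C@@H](OC(C)=O)/C(C(=O)OC)=C\CC/C(C)=C/CO | intermediate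
17 | methyl (2E)-2-[(1S,2S)-1-(acetyloxy)-3-bromo-2-hydroxy-4-(methoxycarbonyl)pent-4-en-1-yl]-5-[(2R,3R)-3-(hydroxymethyl)-2-methyloxiran-2-yl]pent-2-enoate | COC(=O)C(=C)C(Br)[C@@H](O)[C@@H](OC(C)=O)/C(C(=O)OC)=C\CC[C@@]1(C)O[C@@H]1CO | intermediate
18 | methyl (2E)-2-[(1S,2S)-1-(acetyloxy)-3-bromo-2-hydroxy-4-(methoxycarbonyl)pent-4-en-1-yl]-5-[(2R,3S)-3-formyl-2-methyloxiran-2-yl]pent-2-enoate | COC(=O)C(=C)C(Br)[C@@H](O)[C@@H](OC(C)=O)/C(C(=O)OC)=C\CC[C@@]1(C)O[C@@H]1C=O | intermediate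
19 | dimethyl (1(10)E,4R,5R,6S,7R,8R,9S)-9-acetoxy-4,5-epoxy-6,8-dihydroxygermacra-1(10),11(13)-diene-12,14-dioate (chromium-bound at O6) | C=C(C(=O)OC)[C@@H]1[C@@H](O)[C@@H](OC(C)=O)/C(C(=O)OC)=C\CC[C@@]2(C)O[C@@H]2[C@H]1O | intermediate
20 | methyl (1(10)E,4R,5R,6S,7R,8R,9S)-9-acetoxy-4,5-epoxy-8-hydroxygermacra-1(10),11(13)-dien-12,6-olid-14-oate | C=C1C(=O)O[C@H]2[C@H]1[C@@H](O)[C@@H](OC(C)=O)/C(C(=O)OC)=C\CC[C@@]1(C)O[C@H]21 | intermediate
21 | (2E)-2-methylbut-2-en-1-ol | C/C=C(\C)CO | starting material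
22 | [(2R,3R)-2,3-dimethyloxiran-2-yl]methanol | OC[C@@]1(C)O[C@@H]1C | intermediate
23 | (2S,3R)-2,3-dimethyloxirane-2-carboxylic acid | OC(=O)[C@@]1(C)O[C@@H]1C | intermediate
24 | (2R,3S)-3-chloro-2-hydroxy-2-methylbutanoic acid | OC(=O)[C@@](C)(O)[C@H](C)Cl | intermediate
25 | (2R,3S)-3-chloro-2-hydroxy-2-methylbutanoic 2,4,6-trichlorobenzoic anhydride | O=C(OC(=O)[C@@](C)(O)[C@H](C)Cl)c1c(Cl)cc(Cl)cc1Cl | intermediate
26 | methyl (1(10)E,4R,5R,6S,7R,8R,9S)-9-acetoxy-8-{[(2R,3S)-3-chloro-2-hydroxy-2-methylbutanoyl]oxy}-4,5-epoxygermacra-1(10),11(13)-dien-12,6-olid-14-oate (CNP0185503.4) | C=C1C(=O)O[C@H]2[C@H]1[C@@H](OC(=O)[C@@](C)(O)[C@H](C)Cl)[C@@H](OC(C)=O)/C(C(=O)OC)=C\CC[C@@]1(C)O[C@H]21 | target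

**Totals and weak points**

Total step count: 15. Longest linear sequence: 11 steps (geraniol 1 to 26 through steps 1–6, 8–11 and 15).

Most likely to fail, first: step 11. The ten-membered closure must win over oligomerisation and over loss of the C8 oxygen from the allylchromium, and C6/C7 are set only by the ring transition state. The fallback sets out from 16 and rejoins at 26. MnO2 (CH2Cl2, rt) oxidises only the allylic C6 alcohol of 16 to the bromo hydroxy dienal F1. CrCl2 (DMF/THF, high dilution) closes this unhindered enal through the chromium-bound seco hydroxy ester F2 to the 4,5-dehydro hydroxy lactone F3, still forming carbocycle and lactone together. Yamaguchi acylation with 25 (made from 24 as in step 15) gives the 4,5-dehydro target F4. m-CPBA (CH2Cl2, NaHCO3, 0 °C) then epoxidises only the electron-rich trisubstituted C4=C5 bond, from the outer face of the ring, to give 26. The epoxide is thus moved from reagent control on the open chain to ring control at the end.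

Second: step 8. The γ-bromoallylation is without direct precedent; attack through the CH2 terminus or further reduction of the product bromide could intervene. The fallback sets out from 12 and rejoins at 16. Compound 13 and tetrahydrothiophene (acetone, rt) give the allylic sulfonium bromide F5. Its ylide (K2CO3, MeCN, 0 °C) adds to 12 and closes to the vinyl epoxide F6 (sulfonium ylide epoxidation, Felkin–Anh at C8). MgBr2·OEt2 (Et2O, −20 °C) opens the activated allylic C7–O bond with bromide to give 16.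

Third: step 4. An alkenylchromium bearing an α-ester is a sluggish nucleophile and the Felkin ratio at C9 may be modest. The fallback sets out from 4 and rejoins at 9. Compounds 4 and 5 without iodination (CH2Cl2, rt) give the (E)-enoate F7. Me2AlSPh (CH2Cl2, −78 °C) adds to C1 and the aluminium enolate is trapped by 8 to give the β-hydroxy sulfide F8 (thiolate-triggered Michael–aldol, Felkin–Anh at C9). NaIO4 (MeOH/H2O) gives the sulfoxide F9, whose syn-elimination (toluene, 80 °C) restores the C1=C10 bond and gives 9.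

**Further compounds**

F1 | step 11 | methyl (2E,6E)-2-[(1S,2S)-1-(acetyloxy)-3-bromo-2-hydroxy-4-(methoxycarbonyl)pent-4-en-1-yl]-6-methyl-8-oxoocta-2,6-dienoate | COC(=O)C(=C)C(Br)[C@@H](O)[C@@H](OC(C)=O)/C(C(=O)OC)=C\CC/C(C)=C/C=O
F2 | step 11 | 4,5-deoxy-(4E) analogue of 19: dimethyl 9-acetoxy-6,8-dihydroxygermacra-1(10),4,11(13)-triene-12,14-dioate with C6–C9 configured as in 19 | C=C(C(=O)OC)[C@@H]1[C@@H](O)[C@@H](OC(C)=O)/C(C(=O)OC)=C\CC/C(C)=C/[C@H]1O
F3 | step 11 | 4,5-deoxy-(4E) analogue of 20: methyl 9-acetoxy-8-hydroxygermacra-1(10),4,11(13)-trien-12,6-olid-14-oate with C6–C9 configured as in 20 | C1/C(C)=C/[C@H]2OC(=O)C(=C)[C@@H]2[C@@H](O)[C@@H](OC(C)=O)/C(C(=O)OC)=C\C1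
F4 | step 11 | 4,5-deoxy-(4E) analogue of 26: the 8-O-[(2R,3S)-3-chloro-2-hydroxy-2-methylbutanoyl] ester of F3 | C1/C(C)=C/[C@H]2OC(=O)C(=C)[C@@H]2[C@@H](OC(=O)[C@@](C)(O)[C@H](C)Cl)[C@@H](OC(C)=O)/C(C(=O)OC)=C\C1
F5 | step 8 | 1-[2-(methoxycarbonyl)prop-2-en-1-yl]thiolan-1-ium bromide | COC(=O)C(=C)C[S+]1CCCC1.[Br-]
F6 | step 8 | methyl (2E,6E)-2-[(S)-(acetyloxy){(2R)-3-[1-(methoxycarbonyl)ethenyl]oxiran-2-yl}methyl]-8-hydroxy-6-methylocta-2,6-dienoate (both C7 epimers) | COC(=O)C(=C)C1O[C@H]1[C@@H](OC(C)=O)/C(C(=O)OC)=C\CC/C(C)=C/CO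
F7 | step 4 | methyl (2E,6E)-6-methyl-8-[(triethylsilyl)oxy]octa-2,6-dienoate | COC(=O)/C=C/CC/C(C)=C/CO[Si](CC)(CC)CC
F8 | step 4 | methyl (6E)-2-[(S)-[(4R)-2,2-dimethyl-1,3-dioxolan-4-yl](hydroxy)methyl]-6-methyl-3-(phenylsulfanyl)-8-[(triethylsilyl)oxy]oct-6-enoate (C2 and C3 as mixtures) | CC1(C)OC[C@@H](O1)[C@@H](O)C(C(=O)OC)C(Sc1ccccc1)CC/C(C)=C/CO[Si](CC)(CC)CC
F9 | step 4 | methyl (6E)-3-(benzenesulfinyl)-2-[(S)-[(4R)-2,2-dimethyl-1,3-dioxolan-4-yl](hydroxy)methyl]-6-methyl-8-[(triethylsilyl)oxy]oct-6-enoate (C2 and C3 and sulfur as mixtures) | CC1(C)OC[C@@H](O1)[C@@H](O)C(C(=O)OC)C(CC/C(C)=C/CO[Si](CC)(CC)CC)S(=O)c1ccccc1
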